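A small charge of substrate in the midnight run and a larger one in the dusk run were what I had to go on. South's charge is larger than midnight's and smaller than dusk's, and south-west's is larger than both.

the same everywhere: free catalyst 25 mM
- midnight: substrate 0.094 M (fed, over 6.0 min); gas 200 mM (held); run made earlier
- dusk: substrate 0.31 M (fed, over 6.0 min); gas 200 mM (held); run made earlier
- south-west: substrate 0.50 M (fed, over 6.0 min); gas 200 mM (held); time 25 min
- south: substrate 0.12 M; gas 200 mM; everything together at the start; time 25 min

| run | time / min | product / % | substrate / % |
|---|---|---|---|
| midnight | 4.00 | 0.6 | 62.4 |
| midnight | 8.00 | 6.3 | 85.4 |
| midnight | 10.0 | 11.5 | 82.0 |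
| midnight | 15.0 | 24.3 | 70.7 |
| midnight | 20.0 | 35.2 | 60.2 |
| dusk | 1.50 | 0 | 24.0 |
| dusk | 4.00 | 0.1 | 63.1 |
| dusk | 8.00 | 5.1 | 90.6 |
| dusk | 12.0 | 9.7 | 84.8 |
| dusk | 20.0 | 21.8 | 74.3 |

(each reading ± 0.5 percentage points)

- for product the idle complex is counted in
- at the start none of reagent is dissolved
- the numbers in the tables scatter with a standard deviation of 0.5 percentage points
- steps that have been proposed: substrate + free catalyst -> catalyst intermediate A; catalyst intermediate A -> catalyst intermediate B; reagent + catalyst intermediate B -> catalyst intermediate C; catalyst intermediate C -> catalyst intermediate D; catalyst intermediate D -> free catalyst + product; free catalyst + product <-> idle complex; gas <-> reagent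
- percentages count the whole charge, also what has not yet gone in

1. the flask that ends with the higher amount of product, in percent of the substrate charged, or "neither" when 2 percentage points or less lies between them (south-west / south / neither)
2. final product, as a percentage of the substrate charged, in south-west
3. final product, as a percentage of the substrate charged, in south

I began with the shortest time on the ladder. Reagent was absent at the start, and the product lines of the two fed runs, drawn back, met zero at about 4.74 min, which I read as the wait in a fed flask, and I used it for south-west. Substrate in a steady feed goes in on average at the mid-point of the feed, 3.00 min after the start. South has no feed, so I took that off and gave south a wait of 1.74 min.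

The next rung was the steady pace. Midnight gained its charge at a rate that would take 42.2 min for the whole of it, and dusk at a rate that would take 71.9 min. At 20.0 min the readings fell short of the charge, and I read that shortfall as substrate held on the catalyst: 17.3% of the catalyst charged in midnight, 48.4% in dusk.

So I solved both ends. With a small charge the catalyst stands mostly open and the pace follows the charge (pseudo-first-order), so this time stays constant. With a large charge the pace has a ceiling, so the time grows with the charge. I joined the ends with a straight line through the two runs. The turnover time of south, its minutes to whole conversion at the steady late pace, came out at 45.8 min, and that of south-west at 97.9 min. Both are longer than the 25 min of the run, so I kept the product line straight. The product fraction is then the time after the wait divided by the turnover time: 20.7% for south-west and 50.8% for south.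

The forecast named south as the higher flask, with 20% for south-west and 44% for south, on the ground that the “catalyst is therefore approaching saturation”. For south its figure is lower than mine.

The flask gave south as the higher, with 20.5% in south-west and 45.7% in south, so the forecast stood. At the end, free catalyst was 34.8% of the catalyst charged in south-west and 81.5% in south. Taken with my wait for south, the result in south stands for a turnover time of 50.9 min, longer than my 45.8 min, so my figure for south lay above the flask by 5.1 percentage points.

    substrate + free catalyst → catalyst intermediate A (k = 1.50 L mol⁻¹ min⁻¹)
    catalyst intermediate A → catalyst intermediate B (k = 95.0 min⁻¹)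
    reagent + catalyst intermediate B → catalyst intermediate C (k = 9.10 L mol⁻¹ min⁻¹)
    catalyst intermediate C → catalyst intermediate D (k = 2.50 min⁻¹)
    catalyst intermediate D → free catalyst + product (k = 33.0 min⁻¹)
    free catalyst + product ⇌ idle complex (K = 0.960 L mol⁻¹, k = 0.250 L mol⁻¹ min⁻¹)
    gas ⇌ reagent, rate k7*(csat - [reagent]) (kL = 0.0350 min⁻¹)

The same flask as south, read at 15 min, gets 29.0% from my turnover time and 26.1% from the longer one. The computed flask holds 26.2%.

(The earlier runs and the new flask are calculated from invented constants.)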